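Don't weigh the protic impurity against the substrate. Winter's 6.00 mM is 30.0% of the substrate charge, but the target needs partner too, and partner is the limiting reagent: 12.0 mM against 20 mM of substrate.

| flask | substrate | partner | protic impurity | remark | time |
|---|---|---|---|---|---|
| alder | 30 mM | 0.60 equiv | 0.60 mM | run made earlier |  |
| larch | 40 mM | 0.60 equiv | 0.60 mM | run made earlier |  |
| dusk | 20 mM | 0.600 equiv | 0.600 mM |  | 80 min |
| dawn | 20 mM | 0.600 equiv | 2.00 mM |  | 80 min |
| winter | 20 mM | 0.600 equiv | 6.00 mM |  | 80 min |

- alder (time / min: target / %): 6.00: 4.5; 12.0: 8.6; 15.0: 13.7; 25.0: 21.4; 30.0: 26.7
- larch (time / min: target / %): 2.50: 3.8; 4.00: 2.0; 8.00: 5.3; 15.0: 15.1; 30.0: 31.5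

(standard deviation of a reading: 1 percentage point)

- amount of target at the end, in percent of the substrate charged for dusk, dawn, winter, in this order
- how the row runs (rises all the way / rises, then falls / falls, then rises / hardly changes / falls all the way)

- "hardly changes" means that all values lie within two and a half points (for a concentration: within two and a half percent of the largest)
- no earlier run changes the charge of protic impurity; that part of a forecast is a guess

So reckon the impurity's claim, which in winter is 50.0%: impurity charged over partner charged. In dusk it is 5.00%. Both earlier runs hold the impurity at 0.60 mM, so it is your guess that each impurity molecule takes one partner molecule. On that guess, the partner open to the substrate goes as one minus the claim, and if the target follows it, winter ends at 0.526 of dusk, with the row falling all the way. The forecast says 36%, 32% and 20%, falls all the way, on the guess that “the impurity destroys partner one-for-one”, which puts winter at 0.556 of dusk, above your ratio.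

The flask gives 40.7%, 37.1% and 27.3%, falls all the way, so winter stands at 0.671 of dusk, higher than your ratio.

    substrate + partner ⇌ intermediate (K = 57.0 /M, k = 3.30 /M/min)
    intermediate ⇌ target + released group (K = 0.550 M, k = 0.0550 /min)
    partner + protic impurity → quenched reagent (k = 10.0 /M/min)

At 80.0 min, winter holds 4.75 mM more quenched reagent than dusk, yet 2.68 mM less target, a smaller amount, and dusk still holds 19.5% of its partner against 6.40% in winter. Winter's quenched reagent, 5.34 mM, is 44.5% of the partner charge against a claim of 50.0%. In dawn, with a third of winter's impurity, the claim is 16.7%, and the quenched reagent at 80.0 min, 1.93 mM, is 16.1% of the partner charge.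

The earlier runs and the new flask were computed with constants of no real substance; noise was put on by code.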